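**Plan**

1. Retrosynthesis: the three silyl ethers and the p‑coumarate ester C–O bond are cut first (15 ⇒ alcohol 12 + p‑coumaric acid 13). The exocyclic C3 carbon is then raised to the ester level, a helper that makes C3 an enolate carbon and is reduced again in step 8.
2. The dihydrofuran ring is then cut at O1–C7a and C3–C3a together. O1–C2–C3 is the 1,3‑O,C bis‑nucleophile of an aldol (β‑hydroxy ester 9). The adjacent benzo carbons C7a/C3a are a 1,2‑bis‑electrophile: C7a, ortho to the C7‑OMe, is a former guaiacol OH that becomes a triflate, and C3a carries an iodide.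
3. Forward: arene 4 (3 steps from dihydroconiferyl alcohol) and aldol 9 (3 steps from methyl vanillate) are joined and the ring is closed in one flask (step 7). Ester reduction, Mitsunobu esterification and global desilylation follow.
4. Stereochemistry: C2 comes from the catalyst‑controlled transfer hydrogenation of β‑keto ester 8 and is carried through with its C–O bond intact. C3 is set trans to C2 by thermodynamic equilibration of the ester α‑carbon in step 7.

Key step: step 7

Assumption: the transfer hydrogenation of 8 is taken to follow the facial sense known for aryl alkyl ketones, so the (R,R)‑TsDPEN catalyst should give the (R)‑carbinol; if the sense were opposite, the ligand enantiomer would be exchanged.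

**Step 1**
Reactants: 1 3‑(4‑hydroxy‑3‑methoxyphenyl)propan‑1‑ol (dihydroconiferyl alcohol)
Product: 2 3‑(4‑hydroxy‑3‑iodo‑5‑methoxyphenyl)propan‑1‑ol
Conditions: NIS (1.0 equiv), TsOH·H2O (10 mol %), MeCN, 0 °C → rt
Reagents that add atoms: N‑iodosuccinimide, O=C1CCC(=O)N1I
Why: Electrophilic aromatic iodination directed by the free phenol, whose para position carries the side chain, so iodine should enter the ortho position not flanked by OMe; no stereocentre is formed.

**Step 2**
Reactants: 2 3‑(4‑hydroxy‑3‑iodo‑5‑methoxyphenyl)propan‑1‑ol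
Product: 3 4‑(3‑hydroxypropyl)‑2‑iodo‑6‑methoxyphenyl trifluoromethanesulfonate
Conditions: PhNTf2 (1.1 equiv), Et3N, DMAP (cat.), CH2Cl2, rt
Reagents that add atoms: N‑phenylbis(trifluoromethanesulfonimide), O=S(=O)(N(c1ccccc1)S(=O)(=O)C(F)(F)F)C(F)(F)F
Why: Chemoselective O‑sulfonylation, since PhNTf2 transfers the triflyl group to the phenoxide formed with Et3N but leaves the neutral primary alcohol untouched.

**Step 3**
Reactants: 3 4‑(3‑hydroxypropyl)‑2‑iodo‑6‑methoxyphenyl trifluoromethanesulfonate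
Product: 4 4‑[3‑(tert‑butyldimethylsilyloxy)propyl]‑2‑iodo‑6‑methoxyphenyl trifluoromethanesulfonate
Conditions: TBSCl, imidazole, CH2Cl2, rt
Reagents that add atoms: tert‑butyldimethylsilyl chloride, CC(C)(C)[Si](C)(C)Cl
Why: Standard silylation of the primary alcohol, which masks the side chain against the strong bases of step 7 and the Mitsunobu reaction of step 9.

**Step 4**
Reactants: 5 methyl 4‑hydroxy‑3‑methoxybenzoate (methyl vanillate)
Product: 6 methyl 3‑methoxy‑4‑(triisopropylsilyloxy)benzoate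
Conditions: TIPSCl, imidazole, DMF, rt
Reagents that add atoms: triisopropylsilyl chloride, CC(C)[Si](Cl)(C(C)C)C(C)C
Why: Silylation of the phenol, with the bulky TIPS ether chosen because it must survive lithium amides, hydride and warm alkoxide before fluoride removes it at the end.

**Step 5**
Reactants: 6 methyl 3‑methoxy‑4‑(triisopropylsilyloxy)benzoate; 7 tert‑butyl acetate
Product: 8 tert‑butyl 3‑[3‑methoxy‑4‑(triisopropylsilyloxy)phenyl]‑3‑oxopropanoate
Conditions: 7 (3 equiv), LiHMDS (3.2 equiv), THF, −78 °C; then 6, −78 → −20 °C; aq NH4Cl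
Reagents that add atoms: none
Why: Crossed Claisen condensation in which the lithium enolate of tert‑butyl acetate, used in excess so that a second equivalent deprotonates the product, acylates on the non‑enolisable methyl benzoate.

**Step 6**
Reactants: 8 tert‑butyl 3‑[3‑methoxy‑4‑(triisopropylsilyloxy)phenyl]‑3‑oxopropanoate
Product: 9 tert‑butyl (3R)‑3‑hydroxy‑3‑[3‑methoxy‑4‑(triisopropylsilyloxy)phenyl]propanoate
Conditions: RuCl(p‑cymene)[(R,R)‑TsDPEN] (1 mol %), HCO2H/Et3N (5:2), 40 °C
Reagents that add atoms: none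
Why: Noyori–Ikariya asymmetric transfer hydrogenation, in which the bifunctional Ru–H/N–H catalyst delivers hydride to one face of the aryl ketone through a CH/π‑organised six‑membered transition state, setting the (R)‑carbinol (the future C2) under catalyst control.

**Step 7**
Reactants: 4 4‑[3‑(tert‑butyldimethylsilyloxy)propyl]‑2‑iodo‑6‑methoxyphenyl trifluoromethanesulfonate; 9 tert‑butyl (3R)‑3‑hydroxy‑3‑[3‑methoxy‑4‑(triisopropylsilyloxy)phenyl]propanoate
Product: 11 tert‑butyl (2R,3R)‑5‑[3‑(tert‑butyldimethylsilyloxy)propyl]‑7‑methoxy‑2‑[3‑methoxy‑4‑(triisopropylsilyloxy)phenyl]‑2,3‑dihydro‑1‑benzofuran‑3‑carboxylate, via open‑chain α‑aryl aldol triflate 10 (not isolated)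
Conditions: 9, LDA (2.1 equiv), THF, −78 → −20 °C; then 4, LiHMDS (1.2 equiv), Pd2(dba)3 (2.5 mol %), t‑BuXPhos (6 mol %), toluene, rt → 60 °C; then t‑BuOH (5 equiv), 60 °C; aq NH4Cl
Reagents that add atoms: none
Why: Proposed new method: Pd(0)/t‑BuXPhos adds first to the C–I bond of 4, the enolate carbon of the pre‑formed alkoxide–enolate dianion of 9 (Fráter–Seebach type) transmetalates and C–C reductive elimination gives 10 (bond C3–C3a); the same catalyst then adds to the neighbouring C–OTf bond, the lithium alkoxide binds to Pd and C(aryl)–O reductive elimination forms O1–C7a. The closest known reaction types are the Pd‑catalysed tandem C‑arylation/O‑arylation of ketone and β‑keto ester enolates with 1,2‑dihaloarenes (benzofuran synthesis), the α‑arylation of tert‑butyl ester lithium enolates and the intramolecular Pd etherification of secondary alkoxides, merged here on an aldol so that the carbinol carbon stays sp3. The one ring that closes, the dihydrofuran, does so at oxygen by reductive elimination from a six‑membered aryl–Pd–alkoxide chelate, which gives the five‑membered ring. C2 is not a new centre: none of its bonds is broken, retro‑aldol is blocked because the arylated aldolate is held as its enolate by the extra base, and β‑elimination of the product enolate is disfavoured because the C2–O1 bond lies in the ring plane, orthogonal to the enolate π system; the new centre C3 is controlled by C2 under thermodynamic conditions, LiOt‑Bu/t‑BuOH equilibrating the ester α‑carbon to the trans isomer. The step needs site selectivity on the arene (carbon to the position meta to OMe, oxygen to the position ortho to OMe), secured by oxidative addition to C–I before C–OTf and by enolate C‑arylation being far faster than alkoxide O‑arylation, and it needs closure by the alkoxide and not by the enolate oxygen, which the C‑bound nature of Pd ester enolates and the bulk of the tert‑butyl ester should secure.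

**Step 8**
Reactants: 11 tert‑butyl (2R,3R)‑5‑[3‑(tert‑butyldimethylsilyloxy)propyl]‑7‑methoxy‑2‑[3‑methoxy‑4‑(triisopropylsilyloxy)phenyl]‑2,3‑dihydro‑1‑benzofuran‑3‑carboxylate
Product: 12 {(2R,3S)‑5‑[3‑(tert‑butyldimethylsilyloxy)propyl]‑7‑methoxy‑2‑[3‑methoxy‑4‑(triisopropylsilyloxy)phenyl]‑2,3‑dihydro‑1‑benzofuran‑3‑yl}methanol
Conditions: LiAlH4, THF, 0 °C; Fieser work‑up
Reagents that add atoms: none
Why: Hydride reduction of the ester to the primary alcohol, after which C3 is no longer epimerisable (the descriptor changes from 3R to 3S only through the priority change), and both silyl ethers are stable to LiAlH4 at 0 °C.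

**Step 9**
Reactants: 12 {(2R,3S)‑5‑[3‑(tert‑butyldimethylsilyloxy)propyl]‑7‑methoxy‑2‑[3‑methoxy‑4‑(triisopropylsilyloxy)phenyl]‑2,3‑dihydro‑1‑benzofuran‑3‑yl}methanol; 13 (E)‑3‑(4‑hydroxyphenyl)prop‑2‑enoic acid (p‑coumaric acid)
Product: 14 {(2R,3S)‑5‑[3‑(tert‑butyldimethylsilyloxy)propyl]‑7‑methoxy‑2‑[3‑methoxy‑4‑(triisopropylsilyloxy)phenyl]‑2,3‑dihydro‑1‑benzofuran‑3‑yl}methyl (E)‑3‑(4‑hydroxyphenyl)prop‑2‑enoate
Conditions: PPh3, DIAD, THF, 0 °C → rt
Reagents that add atoms: none
Why: Mitsunobu esterification, in which only the carboxylic acid of 13 is acidic enough to protonate the betaine quickly, so its carboxylate and not a phenol should displace the alkoxyphosphonium ion of the primary carbinol (no stereocentre is involved).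

**Step 10**
Reactants: 14 {(2R,3S)‑5‑[3‑(tert‑butyldimethylsilyloxy)propyl]‑7‑methoxy‑2‑[3‑methoxy‑4‑(triisopropylsilyloxy)phenyl]‑2,3‑dihydro‑1‑benzofuran‑3‑yl}methyl (E)‑3‑(4‑hydroxyphenyl)prop‑2‑enoate
Product: 15 [(2R,3S)‑2‑(4‑hydroxy‑3‑methoxyphenyl)‑5‑(3‑hydroxypropyl)‑7‑methoxy‑2,3‑dihydro‑1‑benzofuran‑3‑yl]methyl (E)‑3‑(4‑hydroxyphenyl)prop‑2‑enoate (CNP0202924.1)
Conditions: TBAF/AcOH (1:1, 3 equiv), THF, 0 °C → rt
Reagents that add atoms: none
Why: Fluoride‑induced Si–O cleavage of the aryl TIPS and alkyl TBS ethers, buffered with acetic acid so that the phenols stay protonated and the cinnamate ester is not attacked.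

**Compound list**

1 | 3‑(4‑hydroxy‑3‑methoxyphenyl)propan‑1‑ol (dihydroconiferyl alcohol) | COc1cc(CCCO)ccc1O | starting material
2 | 3‑(4‑hydroxy‑3‑iodo‑5‑methoxyphenyl)propan‑1‑ol | COc1cc(CCCO)cc(I)c1O | intermediate
3 | 4‑(3‑hydroxypropyl)‑2‑iodo‑6‑methoxyphenyl trifluoromethanesulfonate | COc1cc(CCCO)cc(I)c1OS(=O)(=O)C(F)(F)F | intermediate
4 | 4‑[3‑(tert‑butyldimethylsilyloxy)propyl]‑2‑iodo‑6‑methoxyphenyl trifluoromethanesulfonate | COc1cc(CCCO[Si](C)(C)C(C)(C)C)cc(I)c1OS(=O)(=O)C(F)(F)F | intermediate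
5 | methyl 4‑hydroxy‑3‑methoxybenzoate (methyl vanillate) | COC(=O)c1ccc(O)c(OC)c1 | starting material
6 | methyl 3‑methoxy‑4‑(triisopropylsilyloxy)benzoate | COC(=O)c1ccc(O[Si](C(C)C)(C(C)C)C(C)C)c(OC)c1 | intermediate
7 | tert‑butyl acetate | CC(=O)OC(C)(C)C | starting material
8 | tert‑butyl 3‑[3‑methoxy‑4‑(triisopropylsilyloxy)phenyl]‑3‑oxopropanoate | CC(C)(C)OC(=O)CC(=O)c1ccc(O[Si](C(C)C)(C(C)C)C(C)C)c(OC)c1 | intermediate
9 | tert‑butyl (3R)‑3‑hydroxy‑3‑[3‑methoxy‑4‑(triisopropylsilyloxy)phenyl]propanoate | CC(C)(C)OC(=O)C[C@@H](O)c1ccc(O[Si](C(C)C)(C(C)C)C(C)C)c(OC)c1 | intermediate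
10 | open‑chain α‑aryl aldol triflate: tert‑butyl (3R)‑2‑{5‑[3‑(tert‑butyldimethylsilyloxy)propyl]‑3‑methoxy‑2‑(trifluoromethanesulfonyloxy)phenyl}‑3‑hydroxy‑3‑[3‑methoxy‑4‑(triisopropylsilyloxy)phenyl]propanoate (C2 not defined; present in the flask as its lithium alkoxide/enolate) | CC(C)(C)OC(=O)C(c1cc(CCCO[Si](C)(C)C(C)(C)C)cc(OC)c1OS(=O)(=O)C(F)(F)F)[C@@H](O)c1ccc(O[Si](C(C)C)(C(C)C)C(C)C)c(OC)c1 | intermediate
11 | tert‑butyl (2R,3R)‑5‑[3‑(tert‑butyldimethylsilyloxy)propyl]‑7‑methoxy‑2‑[3‑methoxy‑4‑(triisopropylsilyloxy)phenyl]‑2,3‑dihydro‑1‑benzofuran‑3‑carboxylate (trans) | COc1cc([C@@H]2Oc3c(OC)cc(CCCO[Si](C)(C)C(C)(C)C)cc3[C@H]2C(=O)OC(C)(C)C)ccc1O[Si](C(C)C)(C(C)C)C(C)C | intermediate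
12 | {(2R,3S)‑5‑[3‑(tert‑butyldimethylsilyloxy)propyl]‑7‑methoxy‑2‑[3‑methoxy‑4‑(triisopropylsilyloxy)phenyl]‑2,3‑dihydro‑1‑benzofuran‑3‑yl}methanol | COc1cc([C@@H]2Oc3c(OC)cc(CCCO[Si](C)(C)C(C)(C)C)cc3[C@H]2CO)ccc1O[Si](C(C)C)(C(C)C)C(C)C | intermediate
13 | (E)‑3‑(4‑hydroxyphenyl)prop‑2‑enoic acid (p‑coumaric acid) | O=C(O)/C=C/c1ccc(O)cc1 | starting material
14 | {(2R,3S)‑5‑[3‑(tert‑butyldimethylsilyloxy)propyl]‑7‑methoxy‑2‑[3‑methoxy‑4‑(triisopropylsilyloxy)phenyl]‑2,3‑dihydro‑1‑benzofuran‑3‑yl}methyl (E)‑3‑(4‑hydroxyphenyl)prop‑2‑enoate | COc1cc([C@@H]2Oc3c(OC)cc(CCCO[Si](C)(C)C(C)(C)C)cc3[C@H]2COC(=O)/C=C/c2ccc(O)cc2)ccc1O[Si](C(C)C)(C(C)C)C(C)C | intermediate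
15 | [(2R,3S)‑2‑(4‑hydroxy‑3‑methoxyphenyl)‑5‑(3‑hydroxypropyl)‑7‑methoxy‑2,3‑dihydro‑1‑benzofuran‑3‑yl]methyl (E)‑3‑(4‑hydroxyphenyl)prop‑2‑enoate | COc1cc([C@@H]2Oc3c(OC)cc(CCCO)cc3[C@H]2COC(=O)/C=C/c2ccc(O)cc2)ccc1O | target

**Step count and risks**

Total steps: 10. Longest linear sequence: 7 (steps 1–3 or 4–6, then 7–10).

Steps most likely to fail:

1. Step 7 (Proposed new method). Transmetalation of the hindered β‑oxido enolate may be slower than decay of the arylpalladium iodide. The triflate may be lost by sulfonyl transfer to the lithium alkoxide or amide, which would also open a ring closure through the phenoxide with inversion at C2. β‑Hydride elimination from the Pd alkoxide would oxidise the carbinol, and the enolate oxygen may close the ring in place of the alkoxide. The fallback uses known chemistry and sets out from 8 and 4. The sp2 version of the annulation, a Pd‑catalysed tandem C‑arylation/O‑arylation of the β‑keto ester (Pd2(dba)3, Xantphos, Cs2CO3, toluene, 100 °C), should give tert‑butyl 5‑[3‑(tert‑butyldimethylsilyloxy)propyl]‑7‑methoxy‑2‑[3‑methoxy‑4‑(triisopropylsilyloxy)phenyl]‑1‑benzofuran‑3‑carboxylate F1. Dissolving‑metal reduction of the 2,3‑double bond (Mg, MeOH/THF, 0 °C → rt), with equilibration by the methoxide formed, should give the trans ester as the racemate, that is 11 together with its (2S,3S)‑enantiomer F2. Preparative chromatography on a chiral stationary phase removes F2, and the route is rejoined at 11.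

2. Step 9. A phenol may be O‑alkylated by the alkoxyphosphonium ion in competition with the carboxylate, activation of the β‑branched carbinol may be slow, and the product may be hard to free from the phosphine oxide. The fallback sets out from 12 and builds the cinnamate on the substrate instead of coupling it. Heating 12 with Meldrum's acid (toluene, 90 °C) should give the malonic half‑ester 3‑({(2R,3S)‑5‑[3‑(tert‑butyldimethylsilyloxy)propyl]‑7‑methoxy‑2‑[3‑methoxy‑4‑(triisopropylsilyloxy)phenyl]‑2,3‑dihydro‑1‑benzofuran‑3‑yl}methoxy)‑3‑oxopropanoic acid F3. Knoevenagel–Doebner condensation of F3 with 4‑hydroxybenzaldehyde (pyridine, piperidine cat., 60 °C) should give the (E)‑p‑coumarate with decarboxylation and rejoin the route at 14.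

3. Step 6. Facial discrimination may be incomplete with the electron‑rich aryl ketone, or the β‑keto ester may chelate and slow the catalyst; either would lower the enantiomeric purity of every later compound. The fallback sets out from 8 and replaces asymmetric reduction by kinetic resolution. NaBH4 (MeOH, 0 °C) gives the racemic carbinol, that is 9 together with tert‑butyl (3S)‑3‑hydroxy‑3‑[3‑methoxy‑4‑(triisopropylsilyloxy)phenyl]propanoate F4. Lipase‑catalysed acylation (Burkholderia cepacia lipase, vinyl acetate, MTBE) should, by the Kazlauskas rule with the aryl group as the large substituent, convert the (R)‑carbinol into tert‑butyl (3R)‑3‑acetoxy‑3‑[3‑methoxy‑4‑(triisopropylsilyloxy)phenyl]propanoate F5. F4 is separated by chromatography, and lipase‑mediated butanolysis of F5 (n‑BuOH, MTBE) returns 9.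

**Further compounds**

F1 | step 7 | tert‑butyl 5‑[3‑(tert‑butyldimethylsilyloxy)propyl]‑7‑methoxy‑2‑[3‑methoxy‑4‑(triisopropylsilyloxy)phenyl]‑1‑benzofuran‑3‑carboxylate | COc1cc(-c2oc3c(OC)cc(CCCO[Si](C)(C)C(C)(C)C)cc3c2C(=O)OC(C)(C)C)ccc1O[Si](C(C)C)(C(C)C)C(C)C
F2 | step 7 | tert‑butyl (2S,3S)‑5‑[3‑(tert‑butyldimethylsilyloxy)propyl]‑7‑methoxy‑2‑[3‑methoxy‑4‑(triisopropylsilyloxy)phenyl]‑2,3‑dihydro‑1‑benzofuran‑3‑carboxylate (enantiomer of 11) | COc1cc([C@H]2Oc3c(OC)cc(CCCO[Si](C)(C)C(C)(C)C)cc3[C@@H]2C(=O)OC(C)(C)C)ccc1O[Si](C(C)C)(C(C)C)C(C)C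
F3 | step 9 | 3‑({(2R,3S)‑5‑[3‑(tert‑butyldimethylsilyloxy)propyl]‑7‑methoxy‑2‑[3‑methoxy‑4‑(triisopropylsilyloxy)phenyl]‑2,3‑dihydro‑1‑benzofuran‑3‑yl}methoxy)‑3‑oxopropanoic acid | COc1cc([C@@H]2Oc3c(OC)cc(CCCO[Si](C)(C)C(C)(C)C)cc3[C@H]2COC(=O)CC(=O)O)ccc1O[Si](C(C)C)(C(C)C)C(C)C
F4 | step 6 | tert‑butyl (3S)‑3‑hydroxy‑3‑[3‑methoxy‑4‑(triisopropylsilyloxy)phenyl]propanoate (enantiomer of 9) | CC(C)(C)OC(=O)C[C@H](O)c1ccc(O[Si](C(C)C)(C(C)C)C(C)C)c(OC)c1
F5 | step 6 | tert‑butyl (3R)‑3‑acetoxy‑3‑[3‑methoxy‑4‑(triisopropylsilyloxy)phenyl]propanoate | CC(C)(C)OC(=O)C[C@@H](OC(C)=O)c1ccc(O[Si](C(C)C)(C(C)C)C(C)C)c(OC)c1
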